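**Retrosynthetic overview**

1. The last C–C bond is the C(sp)–C(sp2) bond of the enyne, made by Sonogashira coupling of dioxane alkyne 19 with (E)-iodoalkene 22 (from dec-9-en-1-ol); the CH2CO2Me group comes from oxidation of a 2-hydroxyethyl arm.
2. Feature used: in the 1,2-dioxane (O1, O2, C3, C4, C5, C6) the O2–C3 bond ends at C3, the only carbinol-type stereocentre, and C3 with its two-carbon arm and the arm's terminal oxygen is a masked oxetane (C2, C3, C4, O). Cutting O2–C3 gives a C6 methoxy hydroperoxyketal tethered to an (R)-oxetane, which is opened with inversion.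
3. The hydroperoxyketal comes from ozonolysis in methanol of a 1,1-disubstituted alkene; C6 is settled after ring closure by acid equilibration to the axial-methoxy epimer.
4. The (R)-oxetane comes from a 1,3-diol monotosylate; its carbinol centre comes from Noyori hydrogenation of a β-keto ester built from methyl acetoacetate dianion and an allylic chloride (dichloride 2 plus a butynyl Grignard reagent).
5. Ring order: oxetane (step 6), then the 1,2-dioxane (step 8), whose formation consumes the oxetane; no other ring is formed.

Key step: step 8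

Remark: compounds 14 and 15 are carried as mixtures of the two epimers at the ketal carbon; only C3 is fixed in the key step, and the ketal carbon is settled in step 9. Peroxides (from step 7 on) are handled on small scale, cold and behind a shield.

**Route**

Step 1
Reactants: 1 (4-bromobut-1-yn-1-yl)trimethylsilane; 2 3-chloro-2-(chloromethyl)prop-1-ene
Product: 4 [6-(chloromethyl)hept-6-en-1-yn-1-yl]trimethylsilane, via silylbutynylmagnesium bromide 3 (not isolated)
Conditions: Mg, THF, 40 °C; then 2 (3 equiv), CuI (5 mol %), THF, −30 to 0 °C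
Reagents that add atoms: none
Why: Copper-catalysed allylic substitution of a Grignard reagent: the silyl cap makes the homopropargylic Grignard reagent accessible, SN2 and SN2′ attack give the same product because the 2-substituted allyl unit is symmetric, and a threefold excess of 2 suppresses the second substitution.

Step 2
Reactants: 5 methyl acetoacetate; 4 [6-(chloromethyl)hept-6-en-1-yn-1-yl]trimethylsilane
Product: 7 methyl 6-methylidene-3-oxo-11-(trimethylsilyl)undec-10-ynoate, via acetoacetate dianion 6 (not isolated)
Conditions: 5, NaH, THF, 0 °C; n-BuLi, 0 °C; then 4, 0 °C to rt; 1 M HCl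
Reagents that add atoms: none
Why: Weiler γ-alkylation of the acetoacetate dianion: the terminal carbanion is the more nucleophilic site and displaces the reactive allylic chloride (SN2 and SN2′ again give one constitution), leaving the alkynylsilane and the alkene untouched.

Step 3
Reactants: 7 methyl 6-methylidene-3-oxo-11-(trimethylsilyl)undec-10-ynoate
Product: 8 methyl (3R)-3-hydroxy-6-methylidene-11-(trimethylsilyl)undec-10-ynoate
Conditions: H2 (4 atm), [RuCl(p-cymene)((R)-BINAP)]Cl (1 mol %), MeOH, 50 °C
Reagents that add atoms: none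
Why: Noyori asymmetric hydrogenation: the β-keto ester chelates ruthenium and the (R)-BINAP ligand directs hydride to the face that gives the (3R)-carbinol (same sense as methyl acetoacetate to methyl (R)-3-hydroxybutanoate), while the remote 1,1-disubstituted alkene and the silyl-capped alkyne carry no directing group and should not be reduced at this low pressure.

Step 4
Reactants: 8 methyl (3R)-3-hydroxy-6-methylidene-11-(trimethylsilyl)undec-10-ynoate
Product: 9 (3R)-6-methylidene-11-(trimethylsilyl)undec-10-yne-1,3-diol
Conditions: LiAlH4, THF, 0 °C; H2O, 15% aq. NaOH, H2O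
Reagents that add atoms: none
Why: Hydride reduction of the ester to the primary alcohol; LiAlH4 at 0 °C leaves the isolated alkene and the non-propargylic alkynylsilane alone, and the carbinol centre is not involved.

Step 5
Reactants: 9 (3R)-6-methylidene-11-(trimethylsilyl)undec-10-yne-1,3-diol
Product: 10 (3R)-3-hydroxy-6-methylidene-11-(trimethylsilyl)undec-10-yn-1-yl 4-methylbenzenesulfonate
Conditions: TsCl (1.05 equiv), Et3N, Me3N·HCl (cat.), CH2Cl2, 0 °C
Reagents that add atoms: 4-methylbenzenesulfonyl chloride, Cc1ccc(cc1)S(Cl)(=O)=O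
Why: Selective sulfonylation of the less hindered primary hydroxyl of a primary/secondary 1,3-diol with a slight excess of TsCl at 0 °C; the stereocentre keeps its C–O bond.

Step 6
Reactants: 10 (3R)-3-hydroxy-6-methylidene-11-(trimethylsilyl)undec-10-yn-1-yl 4-methylbenzenesulfonate
Product: 12 (2R)-2-(3-methylideneoct-7-yn-1-yl)oxetane, via silylated oxetane 11 (not isolated)
Conditions: KOtBu (2.2 equiv), THF, 0 °C to rt; then MeOH, rt
Reagents that add atoms: none
Why: Intramolecular Williamson etherification (4-exo-tet) of the secondary alkoxide onto the primary tosylate leaves the C–O bond of the stereocentre intact, so (R) is retained; methoxide formed on adding methanol then protodesilylates the alkynylsilane in the same flask.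

Step 7
Reactants: 12 (2R)-2-(3-methylideneoct-7-yn-1-yl)oxetane
Product: 14 (2R)-2-(3-hydroperoxy-3-methoxyoct-7-yn-1-yl)oxetane (both ketal epimers), via carbonyl oxide 13 (not isolated)
Conditions: O3 (1 equiv, Sudan Red 7B end point), MeOH/CH2Cl2 (1:4), −78 °C; N2 purge; cold chromatography
Reagents that add atoms: ozone, [O-][O+]=O; methanol, CO
Why: Ozonolysis by the Criegee mechanism: cycloreversion of the primary ozonide of the 1,1-disubstituted alkene gives formaldehyde and the ketone-derived carbonyl oxide, which methanol traps as the methoxy hydroperoxyketal; the terminal alkyne reacts with ozone far more slowly than the alkene, the oxetane is inert, and the new ketal centre forms without control as both epimers.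

Step 8
Reactants: 14 (2R)-2-(3-hydroperoxy-3-methoxyoct-7-yn-1-yl)oxetane (both ketal epimers)
Product: 15 2-[(3S)-6-methoxy-6-(pent-4-yn-1-yl)-1,2-dioxan-3-yl]ethan-1-ol (both C6 epimers; the 6R epimer is 16)
Conditions: Yb(OTf)3 (0.3 equiv), CH2Cl2, 0 °C to rt
Reagents that add atoms: none
Why: Yb(OTf)3 coordinates the oxetane oxygen and the terminal oxygen of the hydroperoxy group attacks oxetane C2 (the secondary carbon carrying the tether) anti to its C–O bond, an SN2 displacement driven by release of four-membered-ring strain; proton loss leaves the former oxetane oxygen as the primary hydroxyl of the two-carbon arm. The closest known reaction type is the Lewis-acid-promoted intramolecular opening of oxetanes by hydroperoxides and hydroperoxyketals, which gives 1,2-dioxolanes and 1,2-dioxanes with inversion at the attacked carbon. The 1,2-dioxane closes by a 6-exo-tet attack that forms the O2–C3 bond. C3 is the only stereocentre set here and is substrate-controlled: backside displacement turns the (R)-oxetane carbon into (3S), while C6 stays a mixture that step 9 corrects. The step needs attack at oxetane C2 rather than C4 (which would require an eight-membered ring) and displacement faster than ionisation of the oxetane carbon or the peroxyketal; the unstabilised secondary carbon, the mild oxophilic activator and the low temperature should secure this, and the terminal alkyne is inert.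

Step 9
Reactants: 15 2-[(3S)-6-methoxy-6-(pent-4-yn-1-yl)-1,2-dioxan-3-yl]ethan-1-ol (both C6 epimers)
Product: 16 2-[(3S,6R)-6-methoxy-6-(pent-4-yn-1-yl)-1,2-dioxan-3-yl]ethan-1-ol
Conditions: CSA (10 mol %), MeOH, rt; NaHCO3
Reagents that add atoms: methanol, CO
Why: Acid-catalysed ketal epimerisation in methanol through reversible ionisation at C6 puts the mixture under thermodynamic control, which should favour the chair with axial methoxy (anomeric effect with O1) and equatorial pentynyl and hydroxyethyl groups, i.e. the 6R epimer; C3 has no ionisable bond and is unchanged, methanol as solvent keeps the ketal a methyl ketal, and the minor epimer can be resubmitted.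

Step 10
Reactants: 16 2-[(3S,6R)-6-methoxy-6-(pent-4-yn-1-yl)-1,2-dioxan-3-yl]ethan-1-ol
Product: 18 [(3S,6R)-6-methoxy-6-(pent-4-yn-1-yl)-1,2-dioxan-3-yl]acetic acid, via dioxanyl acetaldehyde 17 (not isolated)
Conditions: TEMPO (0.2 equiv), PhI(OAc)2 (2.5 equiv), MeCN/H2O (1:1), 0 °C to rt
Reagents that add atoms: water, O
Why: Oxoammonium (TEMPO/PhI(OAc)2) oxidation of the primary alcohol to the aldehyde and, through its hydrate, to the carboxylic acid under near-neutral aqueous conditions that spare the dialkyl peroxide, the peroxyketal and the terminal alkyne; no stereocentre is touched.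

Step 11
Reactants: 18 [(3S,6R)-6-methoxy-6-(pent-4-yn-1-yl)-1,2-dioxan-3-yl]acetic acid
Product: 19 methyl [(3S,6R)-6-methoxy-6-(pent-4-yn-1-yl)-1,2-dioxan-3-yl]acetate
Conditions: TMSCHN2, PhMe/MeOH (4:1), 0 °C
Reagents that add atoms: trimethylsilyldiazomethane, C[Si](C)(C)C=[N+]=[N-]
Why: O-Methylation of the carboxylic acid by TMSCHN2 in the presence of methanol, a neutral esterification chosen because a base could open the β-peroxy ester by elimination.

Step 12
Reactants: 20 dec-9-en-1-ol
Product: 21 dec-9-enal
Conditions: TEMPO (10 mol %), PhI(OAc)2 (1.1 equiv), CH2Cl2, rt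
Reagents that add atoms: none
Why: TEMPO/PhI(OAc)2 oxidation stops at the aldehyde in anhydrous CH2Cl2 and leaves the terminal alkene alone.

Step 13
Reactants: 21 dec-9-enal
Product: 22 (1E)-1-iodoundeca-1,10-diene
Conditions: CrCl2 (6 equiv), CHI3 (2 equiv), 1,4-dioxane/THF (6:1), 0 °C to rt
Reagents that add atoms: iodoform, IC(I)I
Why: Takai olefination: the geminal dichromium species from CHI3 and CrCl2 adds to the aldehyde and anti-elimination should give mainly the (E)-iodoalkene, the dioxane-rich solvent raising the E preference; the terminal alkene is inert.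

Step 14
Reactants: 19 methyl [(3S,6R)-6-methoxy-6-(pent-4-yn-1-yl)-1,2-dioxan-3-yl]acetate; 22 (1E)-1-iodoundeca-1,10-diene
Product: 23 methyl [(3S,6R)-6-[(6E)-hexadeca-6,15-dien-4-yn-1-yl]-6-methoxy-1,2-dioxan-3-yl]acetate
Conditions: PdCl2(PPh3)2 (5 mol %), CuI (10 mol %), Et3N, THF (degassed), rt
Reagents that add atoms: none
Why: Sonogashira coupling of the terminal alkyne with the (E)-iodoalkene at room temperature with retention of alkene geometry; vinyl iodides couple under conditions mild enough for the 1,2-dioxane, the peroxyketal, the methyl ester and the terminal alkene to survive, and neither stereocentre is involved.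

**Compound list**

1 | (4-bromobut-1-yn-1-yl)trimethylsilane | C[Si](C)(C)C#CCCBr | starting material
2 | 3-chloro-2-(chloromethyl)prop-1-ene | C=C(CCl)CCl | starting material
3 | [4-(trimethylsilyl)but-3-yn-1-yl]magnesium bromide | C[Si](C)(C)C#CCC[Mg]Br | intermediate (not isolated)
4 | [6-(chloromethyl)hept-6-en-1-yn-1-yl]trimethylsilane | C[Si](C)(C)C#CCCCC(=C)CCl | intermediate
5 | methyl acetoacetate | COC(=O)CC(C)=O | starting material
6 | methyl acetoacetate 2,4-dianion, sodium lithium salt | [Na+].[Li+].C=C([O-])C=C([O-])OC | intermediate (not isolated)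
7 | methyl 6-methylidene-3-oxo-11-(trimethylsilyl)undec-10-ynoate | COC(=O)CC(=O)CCC(=C)CCCC#C[Si](C)(C)C | intermediate
8 | methyl (3R)-3-hydroxy-6-methylidene-11-(trimethylsilyl)undec-10-ynoate | COC(=O)C[C@H](O)CCC(=C)CCCC#C[Si](C)(C)C | intermediate
9 | (3R)-6-methylidene-11-(trimethylsilyl)undec-10-yne-1,3-diol | OCC[C@H](O)CCC(=C)CCCC#C[Si](C)(C)C | intermediate
10 | (3R)-3-hydroxy-6-methylidene-11-(trimethylsilyl)undec-10-yn-1-yl 4-methylbenzenesulfonate | Cc1ccc(cc1)S(=O)(=O)OCC[C@H](O)CCC(=C)CCCC#C[Si](C)(C)C | intermediate
11 | trimethyl{6-methylidene-8-[(2R)-oxetan-2-yl]oct-1-yn-1-yl}silane | C[Si](C)(C)C#CCCCC(=C)CC[C@@H]1CCO1 | intermediate (not isolated)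
12 | (2R)-2-(3-methylideneoct-7-yn-1-yl)oxetane | C#CCCCC(=C)CC[C@@H]1CCO1 | intermediate
13 | carbonyl oxide of 1-[(2R)-oxetan-2-yl]oct-7-yn-3-one | C#CCCCC(=[O+][O-])CC[C@@H]1CCO1 | intermediate (not isolated)
14 | (2R)-2-(3-hydroperoxy-3-methoxyoct-7-yn-1-yl)oxetane, both ketal epimers | C#CCCCC(OC)(OO)CC[C@@H]1CCO1 | intermediate
15 | 2-[(3S)-6-methoxy-6-(pent-4-yn-1-yl)-1,2-dioxan-3-yl]ethan-1-ol, both C6 epimers | C#CCCCC1(OC)CC[C@@H](CCO)OO1 | intermediate
16 | 2-[(3S,6R)-6-methoxy-6-(pent-4-yn-1-yl)-1,2-dioxan-3-yl]ethan-1-ol | C#CCCC[C@]1(OC)CC[C@@H](CCO)OO1 | intermediate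
17 | [(3S,6R)-6-methoxy-6-(pent-4-yn-1-yl)-1,2-dioxan-3-yl]acetaldehyde | C#CCCC[C@]1(OC)CC[C@@H](CC=O)OO1 | intermediate (not isolated)
18 | [(3S,6R)-6-methoxy-6-(pent-4-yn-1-yl)-1,2-dioxan-3-yl]acetic acid | C#CCCC[C@]1(OC)CC[C@@H](CC(=O)O)OO1 | intermediate
19 | methyl [(3S,6R)-6-methoxy-6-(pent-4-yn-1-yl)-1,2-dioxan-3-yl]acetate | C#CCCC[C@]1(OC)CC[C@@H](CC(=O)OC)OO1 | intermediate
20 | dec-9-en-1-ol | C=CCCCCCCCCO | starting material
21 | dec-9-enal | C=CCCCCCCCC=O | intermediate
22 | (1E)-1-iodoundeca-1,10-diene | C=CCCCCCCC/C=C/I | intermediate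
23 | methyl [(3S,6R)-6-[(6E)-hexadeca-6,15-dien-4-yn-1-yl]-6-methoxy-1,2-dioxan-3-yl]acetate | C=CCCCCCCC/C=C/C#CCCC[C@]1(OC)CC[C@@H](CC(=O)OC)OO1 | target

**Step count**

Total: 14 steps. Longest linear sequence: 12 steps (steps 1–11 and 14).

**Steps most likely to fail**

Step 8. The activator may ionise the hydroperoxyketal (loss of methanol or hydrogen peroxide, then Hock- or Criegee-type fragmentation) faster than it opens the oxetane, or the opening may gain carbocation character and erode the inversion. The fallback is the known base-mediated alkylation of a hydroperoxide by a secondary sulfonate; the leaving oxygen sits where the oxetane oxygen sat, so inversion gives the same (3S) centre. It sets out from diol 9 and comes back at alcohol 15. K2CO3 in MeOH removes the alkynylsilane to give (3R)-6-methylideneundec-10-yne-1,3-diol F1. TBSCl and imidazole (CH2Cl2, 0 °C) silylate the primary hydroxyl to give (3R)-1-[(tert-butyldimethylsilyl)oxy]-6-methylideneundec-10-yn-3-ol F2. MsCl and Et3N give (3R)-1-[(tert-butyldimethylsilyl)oxy]-6-methylideneundec-10-yn-3-yl methanesulfonate F3. Ozonolysis in MeOH/CH2Cl2 at −78 °C gives, through the carbonyl oxide of the C6 ketone F4, (3R)-1-[(tert-butyldimethylsilyl)oxy]-6-hydroperoxy-6-methoxyundec-10-yn-3-yl methanesulfonate F5. KOtBu with 18-crown-6 in THF at 0 °C should close the ring by 6-exo-tet displacement with inversion to tert-butyl{2-[(3S)-6-methoxy-6-(pent-4-yn-1-yl)-1,2-dioxan-3-yl]ethoxy}dimethylsilane F6. HF·pyridine in THF removes the silyl ether to give 15.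

Step 3. The catalyst [RuCl(p-cymene)((R)-BINAP)]Cl may also saturate or isomerise the 1,1-disubstituted alkene or reduce the alkyne, or enantioselection may be incomplete. The fallback takes the stereocentre from an enantiopure epoxide instead of making it. It sets out from allylic chloride 4 and comes back at diol 9. Mg in THF at 0 °C (kept cold to avoid a magnesium-ene cyclisation onto the alkyne) gives [2-methylidene-7-(trimethylsilyl)hept-6-yn-1-yl]magnesium chloride F7. CuI-catalysed opening of the purchased building block tert-butyldimethyl{2-[(2S)-oxiran-2-yl]ethoxy}silane F8 at its CH2 terminus gives (3R)-1-[(tert-butyldimethylsilyl)oxy]-6-methylidene-11-(trimethylsilyl)undec-10-yn-3-ol F9; the carbinol centre is untouched and becomes (3R) only through the change in CIP priorities. CSA in MeOH at 0 °C removes the primary silyl ether, leaving the alkynylsilane, to give 9.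

Step 14. PdCl2(PPh3)2-derived zerovalent palladium with its phosphine may cleave the O–O bond, the CuI/Et3N medium may open the β-peroxy ester by elimination, or the alkyne may homocouple. The fallback is a polarity-reversed Stille coupling free of amine, copper and phosphine. It sets out from alkyne 19 and aldehyde 21 and comes back at target 23. N-Iodosuccinimide with AgNO3 (cat.) in acetone converts 19 into methyl [(3S,6R)-6-(5-iodopent-4-yn-1-yl)-6-methoxy-1,2-dioxan-3-yl]acetate F10. The tin variant of the Takai olefination (CrCl2, Bu3SnCHBr2, LiI, THF/DMF) converts 21 into tributyl[(1E)-undeca-1,10-dien-1-yl]stannane F11. PdCl2(MeCN)2 in DMF at rt should couple F10 with F11 with retention of alkene geometry to give 23.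

**Further compounds**

F1 | step 8 | (3R)-6-methylideneundec-10-yne-1,3-diol | OCC[C@H](O)CCC(=C)CCCC#C
F2 | step 8 | (3R)-1-[(tert-butyldimethylsilyl)oxy]-6-methylideneundec-10-yn-3-ol | CC(C)(C)[Si](C)(C)OCC[C@H](O)CCC(=C)CCCC#C
F3 | step 8 | (3R)-1-[(tert-butyldimethylsilyl)oxy]-6-methylideneundec-10-yn-3-yl methanesulfonate | CC(C)(C)[Si](C)(C)OCC[C@H](OS(C)(=O)=O)CCC(=C)CCCC#C
F4 | step 8 | carbonyl oxide of (3R)-1-[(tert-butyldimethylsilyl)oxy]-6-oxoundec-10-yn-3-yl methanesulfonate | CC(C)(C)[Si](C)(C)OCC[C@H](OS(C)(=O)=O)CCC(=[O+][O-])CCCC#C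
F5 | step 8 | (3R)-1-[(tert-butyldimethylsilyl)oxy]-6-hydroperoxy-6-methoxyundec-10-yn-3-yl methanesulfonate, both C6 epimers | CC(C)(C)[Si](C)(C)OCC[C@H](OS(C)(=O)=O)CCC(OC)(OO)CCCC#C
F6 | step 8 | tert-butyl{2-[(3S)-6-methoxy-6-(pent-4-yn-1-yl)-1,2-dioxan-3-yl]ethoxy}dimethylsilane, both C6 epimers | C#CCCCC1(OC)CC[C@@H](CCO[Si](C)(C)C(C)(C)C)OO1
F7 | step 3 | [2-methylidene-7-(trimethylsilyl)hept-6-yn-1-yl]magnesium chloride | C[Si](C)(C)C#CCCCC(=C)C[Mg]Cl
F8 | step 3 | tert-butyldimethyl{2-[(2S)-oxiran-2-yl]ethoxy}silane | CC(C)(C)[Si](C)(C)OCC[C@H]1CO1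
F9 | step 3 | (3R)-1-[(tert-butyldimethylsilyl)oxy]-6-methylidene-11-(trimethylsilyl)undec-10-yn-3-ol | CC(C)(C)[Si](C)(C)OCC[C@H](O)CCC(=C)CCCC#C[Si](C)(C)C
F10 | step 14 | methyl [(3S,6R)-6-(5-iodopent-4-yn-1-yl)-6-methoxy-1,2-dioxan-3-yl]acetate | IC#CCCC[C@]1(OC)CC[C@@H](CC(=O)OC)OO1
F11 | step 14 | tributyl[(1E)-undeca-1,10-dien-1-yl]stannane | C=CCCCCCCC/C=C/[Sn](CCCC)(CCCC)CCCC
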